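**Assumptions (one line each)**
- (S)-(+)-Linalool (coriandrol) is taken as the purchasable enantio-enriched terpene; its ee must be checked, and the (R)-enantiomer would give ent-aplyviolene by the same route.
- Locants in the text follow aplyviolene numbering: C4 = CMe2, C5/C9 = ring fusion, C8 = quaternary C, C10 = ring carbon bearing the exocyclic CH2 (C20), C11 = lactone C=O, C12 = CH2, C13/C14 = ring CH, C15 = acylal CH, C16 = acetoxy acetal CH. "β" is the face of H-5.

**Retrosynthetic overview**
1. Aplyviolene ⇐ acetylation of the bridged lactol ⇐ acid-triggered transannular acetalisation of a 6-methoxy-δ-lactone carrying a masked C16 aldehyde, installed by radical conjugate addition anti to C8.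
2. That lactone ⇐ ring-closing metathesis of an acrylate acylal with the C14 vinyl group.
3. The C8–C14 bond, with both stereocentres ⇐ anionic oxy-Cope [3,3] of a 10-allyl bicyclic tertiary alkoxide (chair TS); this also returns the C10 ketone for methylenation.
4. Bicyclic enone ⇐ intramolecular alkene acylation (seven-membered ring) ⇐ chain extension of an aldehyde whose C5 stereocentre and C4 quaternary carbon come from an Ireland–Claisen [3,3] on the isobutyrate of (S)-1-methylcyclopent-2-enol ⇐ RCM of (S)-linalool.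
5. Ring order: cyclopentene → cycloheptenone → δ-lactone → THF bridge.

**Route**

Step 1
Reactants: 1, (S)-(+)-linalool
Product: 2, (1S)-1-methylcyclopent-2-en-1-ol
Conditions: Grubbs II (0.5 mol%), CH2Cl2, 23 °C (isobutene lost)
Reagents that add atoms: none
Why: Ring-closing metathesis joins the vinyl group and the prenyl alkene to a cyclopentene; the carbinol stereocentre is not touched.

Step 2
Reactants: 2; 3, 2-methylpropanoyl chloride
Product: 4, (1S)-1-methylcyclopent-2-en-1-yl 2-methylpropanoate
Conditions: n-BuLi, THF, −78 °C; then 3, −78 → 0 °C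
Reagents that add atoms: 2-methylpropanoyl chloride, CC(C)C(Cl)=O
Why: O-acylation of the tertiary lithium alkoxide avoids acid, which would dehydrate the tertiary allylic alcohol; no stereocentre changes.

Step 3
Reactants: 4
Product: 5, 2-methyl-2-[(1R)-3-methylcyclopent-2-en-1-yl]propanoic acid
Conditions: LDA, THF, −78 °C; TMSCl; −78 → 65 °C; aq. HCl work-up
Reagents that add atoms: none
Why: Ireland–Claisen [3,3] rearrangement: the silyl ketene acetal bonds to C5 on the face the C–O bond leaves (suprafacial 1,3-chirality transfer), giving the C4 quaternary carbon and (R)-C5; chair versus boat is irrelevant because the migrating carbon is CMe2.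

Step 4
Reactants: 5
Product: 6, 2-methyl-2-[(1R)-3-methylcyclopent-2-en-1-yl]propanal
Conditions: (COCl)2, cat. DMF, CH2Cl2, 0 °C; then LiAlH(Ot-Bu)3, THF, −78 °C
Reagents that add atoms: none
Why: Partial reduction of the hindered acid chloride stops at the non-enolisable aldehyde.

Step 5
Reactants: 6; 7, (2-carboxyethyl)triphenylphosphonium bromide
Product: 8, (3Z)-5-methyl-5-[(1R)-3-methylcyclopent-2-en-1-yl]hex-3-enoic acid
Conditions: 7, NaHMDS (2.2 equiv), THF, −78 → 23 °C
Reagents that add atoms: (2-carboxyethyl)triphenylphosphonium bromide, OC(=O)CC[P+](c1ccccc1)(c1ccccc1)c1ccccc1.[Br-]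
Why: Wittig olefination with a non-stabilised carboxylate ylide adds C2, C1 and C10 in one step; alkene geometry is irrelevant because it is reduced next.

Step 6
Reactants: 8
Product: 9, 5-methyl-5-[(1R)-3-methylcyclopent-2-en-1-yl]hexanoic acid
Conditions: H2 (1 atm), (Ph3P)3RhCl (5 mol%), PhH–EtOH, 23 °C
Reagents that add atoms: none
Why: Wilkinson hydrogenation reduces the cis-disubstituted alkene and leaves the trisubstituted ring alkene.

Step 7
Reactants: 9
Product: 10, (8aS)-3,8,8-trimethyl-2,5,6,7,8,8a-hexahydroazulen-4(1H)-one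
Conditions: (COCl)2, cat. DMF, CH2Cl2; then SnCl4, −78 → 0 °C; then DBU, 23 °C
Reagents that add atoms: none
Why: Intramolecular Friedel–Crafts-type alkene acylation: the acylium attacks C9 (tertiary cation at C8) to close the seven-membered ring, and DBU gives the conjugated tetrasubstituted enone; C5 is untouched.

Step 8
Reactants: 10; 11, allylmagnesium bromide
Product: 12, (4S,8aS)-3,8,8-trimethyl-4-(prop-2-en-1-yl)-1,2,4,5,6,7,8,8a-octahydroazulen-4-ol (allyl cis to H-8a)
Conditions: anhydrous CeCl3, 11, THF, −78 °C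
Reagents that add atoms: allylmagnesium bromide, C=CC[Mg]Br
Why: Allylcerium 1,2-addition (no enolisation or 1,4-addition) is expected from the β-face, because the C1–C4 loop and gem-dimethyl group of the seven-membered ring lie on the α-face; this sets C10.

Step 9
Reactants: 12; 13, acrolein dimethyl acetal
Product: 14, (4S,8aS)-4-[(2E)-4,4-dimethoxybut-2-en-1-yl]-3,8,8-trimethyl-1,2,4,5,6,7,8,8a-octahydroazulen-4-ol
Conditions: 13 (5 equiv), Hoveyda–Grubbs II (5 mol%), CH2Cl2, 40 °C
Reagents that add atoms: acrolein dimethyl acetal, C=CC(OC)OC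
Why: Cross-metathesis of the terminal allyl group with the acetal gives the E-alkene; the tetrasubstituted ring alkene does not react.

Step 10
Reactants: 14
Product: 15, (3S,3aR,8aR)-3-[(2R)-1,1-dimethoxybut-3-en-2-yl]-3,8,8-trimethyloctahydroazulen-4(1H)-one (cis-fused)
Conditions: KH, 18-crown-6, THF, 0 → 23 °C; then MeOH, 23 °C; aq. NH4Cl
Reagents that add atoms: none
Why: Anionic oxy-Cope [3,3] rearrangement: the β-allyl group on C10 migrates suprafacially to the β-face of C8 through a chair TS, so the E-alkene gives (14R) and the quaternary C8 with Me α. The enolate is then protonated and equilibrated by KOMe to the cis-fused ketone, in which the C9–C10 bond is anti to the bulky C8 substituent.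

Step 11
Reactants: 15; 16, methyltriphenylphosphonium bromide
Product: 17, (3R,3aS,8aR)-3-[(2R)-1,1-dimethoxybut-3-en-2-yl]-3,8,8-trimethyl-4-methylidenedecahydroazulene
Conditions: 16, KOt-Bu, toluene, 80 °C
Reagents that add atoms: methyltriphenylphosphonium bromide, C[P+](c1ccccc1)(c1ccccc1)c1ccccc1.[Br-]
Why: Wittig methylenation under conditions suited to hindered ketones installs C20; C9 stays at the thermodynamic cis fusion and the acetal and vinyl groups are base-stable.

Step 12
Reactants: 17; 18, acrylic anhydride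
Product: 19, (1RS,2R)-1-methoxy-2-[(3R,3aS,8aR)-3,8,8-trimethyl-4-methylidenedecahydroazulen-3-yl]but-3-en-1-yl prop-2-enoate
Conditions: 18 (1.5 equiv), TMSOTf (10 mol%), CH2Cl2, −78 → −40 °C; Et3N quench
Reagents that add atoms: acrylic anhydride, C=CC(=O)OC(=O)C=C
Why: Acetal–anhydride exchange (acetolysis type) via the C15 oxocarbenium replaces one OMe by acryloyloxy; the C15 epimer mixture is erased later.

Step 13
Reactants: 19
Product: 20, (5R,6RS)-6-methoxy-5-[(3R,3aS,8aR)-3,8,8-trimethyl-4-methylidenedecahydroazulen-3-yl]-5,6-dihydro-2H-pyran-2-one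
Conditions: Grubbs II (10 mol%), toluene, 80 °C
Reagents that add atoms: none
Why: Ring-closing metathesis of the acrylate with the C14 vinyl group gives the α,β-unsaturated δ-lactone; the hindered 1,1-disubstituted exocyclic alkene is inert.

Step 14
Reactants: 20; 21, 1,3-dioxolane
Product: 22, (4R,5R,6RS)-4-(1,3-dioxolan-2-yl)-6-methoxy-5-[(3R,3aS,8aR)-3,8,8-trimethyl-4-methylidenedecahydroazulen-3-yl]oxan-2-one
Conditions: 21–MeCN (1:1), (n-Bu4N)4W10O32 (2 mol%), 365 nm, 23 °C
Reagents that add atoms: 1,3-dioxolane, C1COCO1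
Why: Photocatalytic HAT gives the nucleophilic dioxolan-2-yl radical, which adds (Giese) to C13 anti to the bulky C14 substituent; this sets (13R) with C16 trans to C8 on the lactone ring.

Step 15
Reactants: 22; 23, water
Product: 24, (1S,5R,8R)-6-hydroxy-8-[(3R,3aS,8aR)-3,8,8-trimethyl-4-methylidenedecahydroazulen-3-yl]-2,7-dioxabicyclo[3.2.1]octan-3-one (lactol, anomers)
Conditions: 1 M HCl–THF (1:4), 23 °C
Reagents that add atoms: water, O
Why: Acid unmasks the C16 aldehyde and ionises the C15 methoxy acylal; the C16 hydrate oxygen closes onto C15 (transannular acetalisation), which is possible because C16 is 1,3-cis to C15, and the bridge fixes (15S).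

Step 16
Reactants: 24; 25, acetic anhydride
Product: 26, aplyviolene
Conditions: 25, DMAP, pyridine, CH2Cl2, 0 °C
Reagents that add atoms: acetic anhydride, CC(=O)OC(C)=O
Why: Acetylation of the equilibrating lactol on the open exo face (anti to the lactone bridge) gives the (16S) acetate.

**Compound list**

1 | (S)-(+)-linalool | C=C[C@@](C)(O)CCC=C(C)C | starting material
2 | (1S)-1-methylcyclopent-2-en-1-ol | C1=C[C@@](C)(O)CC1 | intermediate
3 | 2-methylpropanoyl chloride | CC(C)C(Cl)=O | starting material
4 | (1S)-1-methylcyclopent-2-en-1-yl 2-methylpropanoate | C1=C[C@@](C)(OC(=O)C(C)C)CC1 | intermediate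
5 | 2-methyl-2-[(1R)-3-methylcyclopent-2-en-1-yl]propanoic acid | OC(=O)C(C)(C)[C@H]1C=C(C)CC1 | intermediate
6 | 2-methyl-2-[(1R)-3-methylcyclopent-2-en-1-yl]propanal | O=CC(C)(C)[C@H]1C=C(C)CC1 | intermediate
7 | (2-carboxyethyl)triphenylphosphonium bromide | OC(=O)CC[P+](c1ccccc1)(c1ccccc1)c1ccccc1.[Br-] | starting material
8 | (3Z)-5-methyl-5-[(1R)-3-methylcyclopent-2-en-1-yl]hex-3-enoic acid | OC(=O)C/C=C\C(C)(C)[C@H]1C=C(C)CC1 | intermediate
9 | 5-methyl-5-[(1R)-3-methylcyclopent-2-en-1-yl]hexanoic acid | OC(=O)CCCC(C)(C)[C@H]1C=C(C)CC1 | intermediate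
10 | (8aS)-3,8,8-trimethyl-2,5,6,7,8,8a-hexahydroazulen-4(1H)-one | O=C1CCCC(C)(C)[C@@H]2CCC(C)=C12 | intermediate
11 | allylmagnesium bromide | C=CC[Mg]Br | starting material
12 | (4S,8aS)-4-allyl-3,8,8-trimethyl-1,2,4,5,6,7,8,8a-octahydroazulen-4-ol | C=CC[C@@]1(O)CCCC(C)(C)[C@@H]2CCC(C)=C12 | intermediate
13 | acrolein dimethyl acetal | C=CC(OC)OC | starting material
14 | (4S,8aS)-4-[(2E)-4,4-dimethoxybut-2-en-1-yl]-3,8,8-trimethyl-1,2,4,5,6,7,8,8a-octahydroazulen-4-ol | COC(OC)/C=C/C[C@@]1(O)CCCC(C)(C)[C@@H]2CCC(C)=C12 | intermediate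
15 | (3S,3aR,8aR)-3-[(2R)-1,1-dimethoxybut-3-en-2-yl]-3,8,8-trimethyloctahydroazulen-4(1H)-one | O=C1CCCC(C)(C)[C@@H]2CC[C@@](C)([C@@H](C=C)C(OC)OC)[C@H]12 | intermediate
16 | methyltriphenylphosphonium bromide | C[P+](c1ccccc1)(c1ccccc1)c1ccccc1.[Br-] | starting material
17 | (3R,3aS,8aR)-3-[(2R)-1,1-dimethoxybut-3-en-2-yl]-3,8,8-trimethyl-4-methylidenedecahydroazulene | C=C1CCCC(C)(C)[C@@H]2CC[C@@](C)([C@@H](C=C)C(OC)OC)[C@H]12 | intermediate
18 | acrylic anhydride | C=CC(=O)OC(=O)C=C | starting material
19 | (1RS,2R)-1-methoxy-2-[(3R,3aS,8aR)-3,8,8-trimethyl-4-methylidenedecahydroazulen-3-yl]but-3-en-1-yl acrylate | C=C1CCCC(C)(C)[C@@H]2CC[C@@](C)([C@@H](C=C)C(OC)OC(=O)C=C)[C@H]12 | intermediate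
20 | (5R,6RS)-6-methoxy-5-[(3R,3aS,8aR)-3,8,8-trimethyl-4-methylidenedecahydroazulen-3-yl]-5,6-dihydro-2H-pyran-2-one | C=C1CCCC(C)(C)[C@@H]2CC[C@@](C)([C@@H]3C(OC)OC(=O)C=C3)[C@H]12 | intermediate
21 | 1,3-dioxolane | C1COCO1 | starting material
22 | (4R,5R,6RS)-4-(1,3-dioxolan-2-yl)-6-methoxy-5-[(3R,3aS,8aR)-3,8,8-trimethyl-4-methylidenedecahydroazulen-3-yl]oxan-2-one | C=C1CCCC(C)(C)[C@@H]2CC[C@@](C)([C@@H]3C(OC)OC(=O)C[C@H]3C4OCCO4)[C@H]12 | intermediate
23 | water | O | starting material
24 | (1S,5R,8R)-6-hydroxy-8-[(3R,3aS,8aR)-3,8,8-trimethyl-4-methylidenedecahydroazulen-3-yl]-2,7-dioxabicyclo[3.2.1]octan-3-one | C=C1CCCC(C)(C)[C@@H]2CC[C@@](C)([C@@H]3[C@@H]4OC(=O)C[C@H]3C(O)O4)[C@H]12 | intermediate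
25 | acetic anhydride | CC(=O)OC(C)=O | starting material
26 | aplyviolene | C=C1CCCC(C)(C)[C@@H]2CC[C@@](C)([C@@H]3[C@@H]4OC(=O)C[C@H]3[C@H](OC(C)=O)O4)[C@H]12 | target

**Totals**
Total steps: 16. Longest linear sequence: 16 (fully linear from (S)-linalool).

**Three steps most likely to fail, with fallbacks**
1. Step 10 (with the facial selectivity of step 8): the alkoxide may fragment by retro-allylation, react through a boat TS, or carry the allyl group on the α-face. Fallback: Luche-reduce enone 10 to the C10 allylic alcohol (its configuration can be corrected by Mitsunobu inversion) and transfer the side chain from oxygen by an Ireland–Claisen rearrangement of its but-3-enoate (C10–O → C8). Then restore the C10 carbonyl by epoxidation and Meinwald rearrangement of the new C9=C10 alkene, and reduce the C15 carboxyl to the acetal level.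
2. Step 12 (and the RCM of the resulting acylal in step 13): the C15 oxocarbenium sits next to an allylic C–H and near the exocyclic alkene, so it may eliminate to a dienol ether or undergo Prins cyclisation. Fallback: carry C15 at the alcohol level. Use (Z)-1,4-bis(4-methoxybenzyloxy)but-2-ene in step 9, then DDQ, acryloyl chloride and RCM to an ordinary unsaturated δ-lactone. Run the same radical addition, then saponify, oxidise C15–OH to the aldehyde (Dess–Martin) and cyclise. This costs three extra steps.
3. Step 15: aqueous acid may epimerise C14, give the fused 2,8-dioxabicyclo[3.3.0] isomer, or isomerise the exocyclic alkene. Fallback: skip the free lactol and form the C16–OAc bond by anhydrous acetolysis of 22 (Ac2O/AcOH, cat. BF3·OEt2, low temperature). The opened dioxolane oxygen traps the C15 oxocarbenium and acetate attacks the C16 oxocarbenium from the exo face.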